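## Structural features

The target (21) is a flavanone: benzene ring A is fused to a dihydropyran-4-one ring C (O1, C2, C3, C4, C4a, C8a), and a 4-hydroxyphenyl ring B is attached to C2 by a single bond. Ring A is hexasubstituted and carries in sequence C4a (acyl), C5–OH, C6–prenyl (3-methylbut-2-enyl), C7–OMe, C8–H and C8a–O1, so the prenyl group lies between two oxygenated carbons and O5 is hydrogen-bonded to the C4 carbonyl. The only stereocentre is C2 (S); it has no stereogenic neighbour, so only the absolute configuration has to be controlled. C2 is benzylic and β to the ketone through O1, and it can be lost by ring opening to the 2'-hydroxychalcone under base or strong acid. The prenyl olefin is the second fragile element: it rules out catalytic hydrogenation, and electrophiles or protic and Lewis acids can add HX to it or close a pyran ring onto O5 or O7. The real difficulty is twofold: the regiochemistry of ring A (prenyl at C6 and not C8, O7 methylated but O5 free) and the setting of C2 as one enantiomer without touching the olefin. The key step exploits the fact that C4 is an isolated carbonyl carbon between C4a and the C3–C2 unit that bears ring B, with O1 on the neighbouring carbon C8a, so that CO can be inserted between an aryl iodide at C4a and a terminal arylacetylene and the ortho oxygen can then close ring C. A 5,7-dimethoxy-6-prenyl ring A derives from a mirror-symmetric phenol, which removes the regiochemical problem before the coupling; the O5/O7 distinction is recovered at the end from the chelation of O5 to C4=O.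

## Logic of the disconnections

21 ⇒ 20. The O5–H and O4'–H bonds are traced back to O5–CH3 and O4'–CH2OCH3. Both phenols have to be masked for the copper hydride step and for the carbonylation, and a methyl group on O5 (the same group as on O7) keeps ring A symmetric early in the route. No skeletal simplification results, but a three-oxygen differentiation problem becomes one that the C4 carbonyl solves by chelation. The forward step must cleave O5–Me and the acetal but not O7–Me, and must neither cyclise or hydrohalogenate the prenyl group nor epimerise C2.

20 ⇒ 18. The C2–H and C3–H bonds are removed, which erases the only stereocentre and leaves the planar, achiral ring C of 18. The gain is that ring C can now be made by an annulation that needs no stereocontrol. The forward step must deliver hydride to one face of C2 in a 1,4-sense, without H2 (prenyl olefin), without 1,2-reduction of C4=O, and with a work-up that avoids base.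

18 ⇒ 8 + 13 + 14. The bonds C4a–C4, C4–C3 and O1–C2 are cut, which takes ring C apart into an aryl iodide, a one-carbon unit and a terminal alkyne. This is the largest gain in simplicity: a hexasubstituted benzene, a para-disubstituted benzene and a gas, joined convergently. The forward step requires that 14 is taken up before the alkyne is transferred, that the oxygen closes the six-membered ring and not the five-membered one, and that the nitrogen base does not intercept the acyl metal species. For these reasons the phenol oxygen of the iodide is carried as its acetate in 8 and is released only after the triple bond has been converted into an enaminone.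

8 ⇒ 6 (through 7). The C–I bond at the future C4a and the O-acetyl bond are cut. In 6 the two carbons ortho to the hydroxyl are related by a mirror plane, so mono-iodination can give only 7. The forward step must iodinate the ring and not the prenyl olefin, must stop after one iodine, and must not let the labile 7 stand; it is acetylated in the same flask.

6 ⇒ 5 ⇒ 2 + 3 (through 4) ⇒ 1. The aryl–CH2 bond of the prenyl group is cut at the ring carbon that lies between the two methoxy groups, and the silyl group is traced back to the free phenol 1. This reduces ring A to two commercial compounds. The forward sequence needs lithiation at that carbon only (the bulky silyl ether in 2 blocks the other two positions) and allylation at the primary carbon of 3.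

13 ⇒ 12 ⇒ 10 + 11 ⇒ 9. The C(sp2)–C(sp) bond of the arylacetylene and the O–CH2OCH3 bond are cut, leading to 9 and 11. The acetal on O4' must survive K2CO3 in methanol, amines, CO under palladium catalysis and the copper hydride, and must leave in the same final operation that frees O5.

## Other disconnections considered

Alternative 1: The cut is C2–C3 of ring C. The precursor is the enol acetal 5,7-dimethoxy-4-methylidene-6-prenyl-2-[4-(triisopropylsilyloxy)phenyl]-4H-1,3-benzodioxine (A2), which would come from the benzodioxin-4-one A1 by carbonyl methylenation with Cp2TiMe2. In the forward key step a chiral aluminium Lewis acid would ionise the C2–O3 acetal bond of A2, and the enolate carbon would recombine with the oxocarbenium carbon to give the flavanone silyl ether A3.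
- In favour: ring C and the stereocentre arise in one event at the correct oxidation level, and no CO is needed. On this structural point the alternative is better than the chosen plan, which needs a separate reduction.
- Against: the acetal stereocentre is destroyed on ionisation, so the sense at C2 would have to come entirely from the chiral counter-ion across an ion pair. The classical rearrangement relays substrate chirality and has no such precedent to lean on. The 4-silyloxybenzyl-stabilised cation is long-lived, could be captured by the prenyl olefin, and the Lewis acid could reopen the product and erode its enantiomeric purity.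
- Ring A: A1 needs a hexasubstituted salicylic acid unit, whose regiochemistry must be solved separately, most plausibly from 6.
- Comparison: the step count would be about equal (methylenation, rearrangement, then O5 demethylation and desilylation), and the final chelation-controlled demethylation is the same problem in both plans. The stereochemical mechanism is less secure than a ligand-controlled hydride addition.

Alternative 2: The cut is through ring A at C5–C6, C7–C8 and C4a–C5. The precursors are the diazoketone (2S)-6-(2-diazoacetyl)-2-[4-(triisopropylsilyloxy)phenyl]-2,3-dihydro-4H-pyran-4-one (A4), in which ring C and C2 already exist, and the ynol ether 1-methoxy-5-methylhex-4-en-1-yne (A5). Forward, irradiation would trigger a Wolff rearrangement of A4, followed by [2+2] addition of A5, four-electron ring opening, six-electron ring closure and tautomerisation to A6, the 4'-O-silyl ether of 21.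
- In favour: the pericyclic cascade places OH at C5, prenyl at C6 and OMe at C7 by its intrinsic regiochemistry and delivers O5 free. No selective demethylation and no strong Lewis acid near the prenyl group are needed, and one mild desilylation finishes the synthesis. On ring A regiochemistry and on the endgame this alternative is the better plan.
- Against: A4 is a doubly activated, fragile diazoketone that takes several steps and hazardous diazo chemistry to make, and the labile A5 must also be prepared. The ketene partner is conjugated to a vinylogous ester, which is an untested electronic situation for this cascade. The thermal stage would expose C2, and the new phenol could be acylated by the ketene.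
- Comparison: it would be shorter after the key step and clearly longer before it, with a longer linear sequence overall.

Alternative 3: The cut is C3=C4 at the enol silane level. The precursor is the diene A7, in which O1 carries the (1S)-1-[4-(methoxymethoxy)phenyl]prop-2-enyl group and C4a carries a 1-(tert-butyldimethylsilyloxy)ethenyl group. A ruthenium alkylidene would join the two terminal olefins with loss of a volatile two-carbon alkene to give the 2H-chromene enol silane A8. A8 is the tert-butyldimethylsilyl analogue of 19, and its hydrolysis would lead to 20.
- In favour: C2 would be set before ring closure by a C–O bond formation of predictable sense (asymmetric allylic etherification or inversion of an enantioenriched allylic alcohol), not by a face-selective reduction. On the security of the stereochemical assignment this is equal to or better than the chosen plan. It also needs no CO.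
- Against: the prenyl olefin is a competing metathesis site, whereas in the chosen plan it is a pure spectator. Ring closure onto a hindered, electron-rich 1,1-disubstituted enol ether is slow. The benzylic and allylic aryl ether bond of A7 is prone to ionisation and to [3,3] shift onto the free C8 position, and forming that ether on a hydrogen-bonded ortho-acyl phenol is difficult. A8 could also racemise by reversible electrocyclic ring opening.
- Comparison: the route would need an ortho-acylated derivative of 6, the etherification, enol silylation, metathesis and hydrolysis before it reaches 20. That is one or two steps more than the chosen plan, with the same last step.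

Key step: step 8

Assumption: (S)-DTBM-SEGPHOS is written in step 9 on the premise that this antipode directs hydride to the face of C2 that gives the 2S product; if the sense is the opposite, the (R)-ligand is used with no other change.

Remark on the chemistry: the precursor and product skeletons map correctly onto the target (phenol C1–C6 become C8a, C4a, C5, C6, C7, C8) and need no correction. Two points are refined: the phenol of the iodide is masked as its acetate (8), and the ring closure through the enaminone is a 6-endo-trig addition–elimination, not a direct 6-endo-dig attack on the alkyne.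

## Route

Step 1
Reactants: 1 3,5-dimethoxyphenol
Product: 2 (3,5-dimethoxyphenoxy)triisopropylsilane
Conditions: TIPSCl, imidazole, DMF, rt
Reagents that add atoms: triisopropylsilyl chloride, CC(C)[Si](Cl)(C(C)C)C(C)C
Why: O-Silylation of a phenol (silyl ether formation); the bulky triisopropylsilyl group makes the oxygen a poor directing group and shields both ortho carbons, which prepares the regioselective lithiation of step 2.

Step 2
Reactants: 2 (3,5-dimethoxyphenoxy)triisopropylsilane; 3 prenyl bromide (1-bromo-3-methylbut-2-ene)
Product: 5 [3,5-dimethoxy-4-(3-methylbut-2-enyl)phenoxy]triisopropylsilane, via aryllithium 4 (not isolated)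
Conditions: n-BuLi, THF, 0 °C → rt; CuBr·SMe2 (10 mol %), 3, −78 °C → rt
Reagents that add atoms: none
Why: Directed ortho-metalation: the C–H between the two methoxy groups is activated by both and is the only one not flanked by the silyloxy group, so 4 should form there. Copper-catalysed allylic substitution at the primary carbon of 3 (SN2; the SN2' path would build a quaternary carbon next to two ortho substituents) then gives 5.

Step 3
Reactants: 5 [3,5-dimethoxy-4-(3-methylbut-2-enyl)phenoxy]triisopropylsilane
Product: 6 3,5-dimethoxy-4-(3-methylbut-2-enyl)phenol
Conditions: TBAF, THF, 0 °C; aq. NH4Cl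
Reagents that add atoms: none
Why: Fluoride-induced cleavage of an aryl silyl ether; no other group in 5 reacts with fluoride.

Step 4
Reactants: 6 3,5-dimethoxy-4-(3-methylbut-2-enyl)phenol
Product: 8 2-iodo-3,5-dimethoxy-4-(3-methylbut-2-enyl)phenyl acetate, via iodophenol 7 (not isolated)
Conditions: NIS (1.0 equiv), CH2Cl2, −40 → 0 °C, dark; then Et3N, Ac2O, DMAP (cat.), 0 °C → rt
Reagents that add atoms: N-iodosuccinimide, O=C1CCC(=O)N1I; acetic anhydride, CC(=O)OC(C)=O
Why: Electrophilic aromatic iodination followed by O-acetylation in the same flask. The two ortho carbons of 6 are mirror images, each ortho to OH and ortho/para to the methoxy groups, so only one mono-iodide can form, and this phloroglucinol-type ring should take up the iodonium ion much faster than the trisubstituted olefin at low temperature. 7 is acetylated at once because an electron-rich ortho-iodophenol is prone to lose iodine and to oxidise, and because the masked phenol is what step 8 needs.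

Step 5
Reactants: 9 4-iodophenol
Product: 10 1-iodo-4-(methoxymethoxy)benzene
Conditions: MOMCl, i-Pr2NEt, CH2Cl2, 0 °C → rt
Reagents that add atoms: chloromethyl methyl ether, COCCl
Why: O-Alkylation of a phenol to a methoxymethyl acetal (Williamson-type etherification); the acetal is stable to all basic, organometallic and hydridic steps that follow. The reagent can be generated in the flask from dimethoxymethane and acetyl chloride with ZnBr2 to avoid handling it neat.

Step 6
Reactants: 10 1-iodo-4-(methoxymethoxy)benzene; 11 trimethylsilylacetylene
Product: 12 {[4-(methoxymethoxy)phenyl]ethynyl}trimethylsilane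
Conditions: PdCl2(PPh3)2 (2 mol %), CuI (4 mol %), Et3N, THF, rt
Reagents that add atoms: none
Why: Sonogashira coupling of an aryl iodide with a terminal alkyne; the silyl group blocks the second alkyne terminus so that only mono-arylation can occur.

Step 7
Reactants: 12 {[4-(methoxymethoxy)phenyl]ethynyl}trimethylsilane
Product: 13 1-ethynyl-4-(methoxymethoxy)benzene
Conditions: K2CO3 (cat.), MeOH, rt
Reagents that add atoms: none
Why: Base-catalysed methanolysis of the C(sp)–Si bond (protodesilylation); the acetal is inert to carbonate, and 13 is used soon after isolation to limit oligomerisation.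

Step 8
Reactants: 8 2-iodo-3,5-dimethoxy-4-(3-methylbut-2-enyl)phenyl acetate; 13 1-ethynyl-4-(methoxymethoxy)benzene; 14 carbon monoxide
Product: 18 5,7-dimethoxy-2-[4-(methoxymethoxy)phenyl]-6-(3-methylbut-2-enyl)chromen-4-one, via acetoxy ynone 15 (not isolated), via acetoxy enaminone 16 (not isolated), via hydroxy enaminone 17 (not isolated)
Conditions: PdCl2(PPh3)2 (5 mol %), Et3N (3 equiv), THF, CO (5 bar), 50 °C; then vent, Et2NH (10 equiv), 60 °C
Reagents that add atoms: none
Why: Copper-free carbonylative Sonogashira coupling followed by amine-mediated annulation; the closest known reaction type is the palladium-catalysed carbonylative annulation of 2-iodophenols or their acetates with terminal alkynes to flavones. PdCl2(PPh3)2 is reduced in the flask to zerovalent palladium, which adds oxidatively to the C–I bond of 8; CO insertion gives an aroyl divalent palladium species (C4a–C4), and amine-assisted transfer of the acetylide of 13 with reductive elimination forms C4–C3 and gives 15. Et2NH then adds to the ynone in conjugate fashion to give 16 and cleaves the aryl acetate to give 17, whose phenol adds to the enaminone β-carbon and expels Et2NH, forming O1–C2. Ring C therefore closes by a 6-endo-trig addition–elimination, which is the net equivalent of a 6-endo-dig closure on the ynone; no stereocentre is formed. The step needs CO uptake ahead of alkyne transfer, which the copper-free conditions, the CO pressure and the ready insertion of CO into a hindered, electron-rich aryl–palladium bond should secure. It needs the aroyl palladium species to escape capture by nitrogen or oxygen nucleophiles, which the tertiary amine in the first stage and the acetate mask ensure. It needs the six-membered and not the five-membered (aurone) ring, which is secured because the triple bond is already an enaminone when the phenol is released, so a 5-exo-dig attack has no substrate. The 5,7-dioxygen-6-prenyl pattern is fixed by the structure of 8, and the unactivated trisubstituted olefin and the acetal are spectators.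

Step 9
Reactants: 18 5,7-dimethoxy-2-[4-(methoxymethoxy)phenyl]-6-(3-methylbut-2-enyl)chromen-4-one
Product: 20 (2S)-5,7-dimethoxy-2-[4-(methoxymethoxy)phenyl]-6-(3-methylbut-2-enyl)chroman-4-one, via silyl enol ether 19 (not isolated)
Conditions: Cu(OAc)2 (5 mol %), (S)-DTBM-SEGPHOS (5.5 mol %), (EtO)2MeSiH (3 equiv), toluene, 0 °C → rt; then 1 M HCl, THF, 0 °C
Reagents that add atoms: none
Why: Asymmetric conjugate reduction of a chromone by a ligated monovalent copper hydride (asymmetric 1,4-hydrosilylation): hydride is delivered to C2 on the face selected by the chiral bisphosphine, so C2 is set as S by catalyst control alone. The copper enolate is silylated to 19, which shields C4 from 1,2-reduction and is hydrolysed by cold dilute acid, which does not affect C2. No H2 is used and the unactivated prenyl olefin is not hydrocuprated; the endocyclic C2–O1 bond lies near the nodal plane of the enolate, which disfavours ring opening.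

Step 10
Reactants: 20 (2S)-5,7-dimethoxy-2-[4-(methoxymethoxy)phenyl]-6-(3-methylbut-2-enyl)chroman-4-one
Product: 21 (2S)-5-hydroxy-2-(4-hydroxyphenyl)-7-methoxy-6-(3-methylbut-2-enyl)chroman-4-one
Conditions: BCl3 (3.5 equiv), CH2Cl2, −78 → −20 °C; pH 7 phosphate buffer, 0 °C
Reagents that add atoms: none
Why: Chelation-controlled Lewis acid dealkylation: BCl3 bridges the C4 carbonyl and the peri O5 methyl ether in a six-membered chelate, so chloride removes that methyl group while the unchelated O7 methyl ether stays, and the same reagent cleaves the acetal on O4'. The low temperature, the absence of free HCl until the buffered quench, and the binding of O5 as a boron chelate should keep the prenyl olefin from cyclising or adding HCl and C2 from epimerising.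

## Compound list

1 | 3,5-dimethoxyphenol | COc1cc(O)cc(OC)c1 | starting material
2 | (3,5-dimethoxyphenoxy)triisopropylsilane | COc1cc(O[Si](C(C)C)(C(C)C)C(C)C)cc(OC)c1 | intermediate
3 | prenyl bromide (1-bromo-3-methylbut-2-ene) | CC(C)=CCBr | starting material
4 | [2,6-dimethoxy-4-(triisopropylsilyloxy)phenyl]lithium | [Li]c1c(OC)cc(O[Si](C(C)C)(C(C)C)C(C)C)cc1OC | intermediate
5 | [3,5-dimethoxy-4-(3-methylbut-2-enyl)phenoxy]triisopropylsilane | COc1cc(O[Si](C(C)C)(C(C)C)C(C)C)cc(OC)c1CC=C(C)C | intermediate
6 | 3,5-dimethoxy-4-(3-methylbut-2-enyl)phenol | COc1cc(O)cc(OC)c1CC=C(C)C | intermediate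
7 | 2-iodo-3,5-dimethoxy-4-(3-methylbut-2-enyl)phenol | COc1cc(O)c(I)c(OC)c1CC=C(C)C | intermediate
8 | 2-iodo-3,5-dimethoxy-4-(3-methylbut-2-enyl)phenyl acetate | COc1cc(OC(C)=O)c(I)c(OC)c1CC=C(C)C | intermediate
9 | 4-iodophenol | Oc1ccc(I)cc1 | starting material
10 | 1-iodo-4-(methoxymethoxy)benzene | COCOc1ccc(I)cc1 | intermediate
11 | trimethylsilylacetylene | C#C[Si](C)(C)C | starting material
12 | {[4-(methoxymethoxy)phenyl]ethynyl}trimethylsilane | COCOc1ccc(C#C[Si](C)(C)C)cc1 | intermediate
13 | 1-ethynyl-4-(methoxymethoxy)benzene | C#Cc1ccc(OCOC)cc1 | intermediate
14 | carbon monoxide | [C-]#[O+] | starting material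
15 | 3,5-dimethoxy-2-{3-[4-(methoxymethoxy)phenyl]prop-2-ynoyl}-4-(3-methylbut-2-enyl)phenyl acetate | COc1cc(OC(C)=O)c(C(=O)C#Cc2ccc(OCOC)cc2)c(OC)c1CC=C(C)C | intermediate
16 | 2-{(2E)-3-(diethylamino)-3-[4-(methoxymethoxy)phenyl]prop-2-enoyl}-3,5-dimethoxy-4-(3-methylbut-2-enyl)phenyl acetate | COc1cc(OC(C)=O)c(C(=O)/C=C(/N(CC)CC)c2ccc(OCOC)cc2)c(OC)c1CC=C(C)C | intermediate
17 | (2E)-3-(diethylamino)-1-[6-hydroxy-2,4-dimethoxy-3-(3-methylbut-2-enyl)phenyl]-3-[4-(methoxymethoxy)phenyl]prop-2-en-1-one | COc1cc(O)c(C(=O)/C=C(/N(CC)CC)c2ccc(OCOC)cc2)c(OC)c1CC=C(C)C | intermediate
18 | 5,7-dimethoxy-2-[4-(methoxymethoxy)phenyl]-6-(3-methylbut-2-enyl)chromen-4-one | COc1cc2oc(-c3ccc(OCOC)cc3)cc(=O)c2c(OC)c1CC=C(C)C | intermediate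
19 | diethoxy({(2S)-5,7-dimethoxy-2-[4-(methoxymethoxy)phenyl]-6-(3-methylbut-2-enyl)-2H-chromen-4-yl}oxy)methylsilane | COc1cc2c(c(OC)c1CC=C(C)C)C(O[Si](C)(OCC)OCC)=C[C@@H](c1ccc(OCOC)cc1)O2 | intermediate
20 | (2S)-5,7-dimethoxy-2-[4-(methoxymethoxy)phenyl]-6-(3-methylbut-2-enyl)chroman-4-one | COc1cc2c(c(OC)c1CC=C(C)C)C(=O)C[C@@H](c1ccc(OCOC)cc1)O2 | intermediate
21 | (2S)-5-hydroxy-2-(4-hydroxyphenyl)-7-methoxy-6-(3-methylbut-2-enyl)chroman-4-one | COc1cc2c(c(O)c1CC=C(C)C)C(=O)C[C@@H](c1ccc(O)cc1)O2 | target

## Step count and least certain steps

Total step count: 10. Longest linear sequence: 7 steps (steps 1, 2, 3, 4, 8, 9, 10, from 1); the alkyne branch is 3 steps (steps 5 to 7).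

Step 8 (key step). The most likely failures are transfer of the alkyne to the aryl palladium species before CO is taken up (slow insertion at the doubly ortho-substituted centre or CO starvation), oxidative homocoupling of the alkyne, and stalling of the acetate aminolysis or of the amine expulsion in the second stage, for which a final acidification with acetic acid would be the first remedy. The fallback dispenses with palladium and CO and makes C4a–C4 by acylation of an aryllithium with a three-carbon unit that already contains C4–C3. It sets out from 7 (isolated after the first operation of step 4, without acetylation) and from 13. Deprotonation of 13 with n-BuLi and acylation with N-methoxy-N-methylcarbamoyl chloride should give N-methoxy-3-[4-(methoxymethoxy)phenyl]-N-methylprop-2-ynamide F1. Treatment of 7 with n-BuLi (2.2 equiv, THF, −78 °C) deprotonates the phenol and exchanges iodine for lithium to give lithium 2-lithio-3,5-dimethoxy-4-(3-methylbut-2-enyl)phenolate F2, which is added to F1 to give, after aqueous NH4Cl, 1-[6-hydroxy-2,4-dimethoxy-3-(3-methylbut-2-enyl)phenyl]-3-[4-(methoxymethoxy)phenyl]prop-2-yn-1-one F3. Et2NH in ethanol at 60 °C converts F3 through 17 into 18, where the route is rejoined.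

Step 9. The 5,7-dimethoxy-2-aryl chromone is an electron-rich vinylogous ester, so slow hydride transfer, competing 1,2-reduction of C4=O, insufficient facial discrimination by the ligand for a 2-aryl substrate, or erosion of configuration by ring opening during hydrolysis are all possible. The fallback separates reduction from stereocontrol. From 18, conjugate reduction with LiBH(s-Bu)3 (THF, −78 °C) should give racemic 5,7-dimethoxy-2-[4-(methoxymethoxy)phenyl]-6-(3-methylbut-2-enyl)chroman-4-one F4. Kinetic resolution by asymmetric transfer hydrogenation with RuCl(p-cymene)[(R,R)-TsDPEN] in HCO2H/Et3N is expected to reduce the 2R ketone to (2R,4R)-5,7-dimethoxy-2-[4-(methoxymethoxy)phenyl]-6-(3-methylbut-2-enyl)chroman-4-ol F5 and to leave the 2S ketone, which is 20. This neither uses H2 nor touches the prenyl group, but it gives at most half of the material.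

Step 10. The risks are acid-induced ring closure of the liberated O5–H onto the prenyl olefin, addition of HCl to that olefin during the quench, partial epimerisation of C2 through Lewis acid-promoted opening of ring C, and over-reaction at the O7 methyl ether. The fallback replaces the single strong boron Lewis acid by two mild, orthogonal operations. From 20, MgI2·OEt2 in THF at 50 °C should remove only the chelated methyl group and give (2S)-5-hydroxy-7-methoxy-2-[4-(methoxymethoxy)phenyl]-6-(3-methylbut-2-enyl)chroman-4-one F6. Methanolysis of the acetal with catalytic HCl in methanol at room temperature then gives 21.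

Step 4. The risks are attack of the iodonium ion on the prenyl olefin, a second iodination at the remaining ortho carbon, and loss of iodine from 7 before it is acetylated. The fallback introduces iodine by way of a carbanion, so that no electrophilic iodine meets the olefin under equilibrating conditions. From 6, MOMCl/i-Pr2NEt should give 1,3-dimethoxy-5-(methoxymethoxy)-2-(3-methylbut-2-enyl)benzene F7. Directed ortho-metalation with n-BuLi (THF, −20 °C), between the acetal oxygen and a methoxy group, gives [2,4-dimethoxy-6-(methoxymethoxy)-3-(3-methylbut-2-enyl)phenyl]lithium F8, and an iodine quench at −78 °C gives 2-iodo-3,5-dimethoxy-1-(methoxymethoxy)-4-(3-methylbut-2-enyl)benzene F9. Mild acetal cleavage with ZnBr2 and n-PrSH in CH2Cl2 at 0 °C returns 7, which is acetylated as in the second operation of step 4 to rejoin the route at 8.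

## Further compounds

F1 | step 8 | N-methoxy-3-[4-(methoxymethoxy)phenyl]-N-methylprop-2-ynamide | CON(C)C(=O)C#Cc1ccc(OCOC)cc1
F2 | step 8 | lithium 2-lithio-3,5-dimethoxy-4-(3-methylbut-2-enyl)phenolate | [Li]Oc1cc(OC)c(CC=C(C)C)c(OC)c1[Li]
F3 | step 8 | 1-[6-hydroxy-2,4-dimethoxy-3-(3-methylbut-2-enyl)phenyl]-3-[4-(methoxymethoxy)phenyl]prop-2-yn-1-one | COc1cc(O)c(C(=O)C#Cc2ccc(OCOC)cc2)c(OC)c1CC=C(C)C
F4 | step 9 | racemic 5,7-dimethoxy-2-[4-(methoxymethoxy)phenyl]-6-(3-methylbut-2-enyl)chroman-4-one | COc1cc2c(c(OC)c1CC=C(C)C)C(=O)CC(c1ccc(OCOC)cc1)O2
F5 | step 9 | (2R,4R)-5,7-dimethoxy-2-[4-(methoxymethoxy)phenyl]-6-(3-methylbut-2-enyl)chroman-4-ol | COc1cc2c(c(OC)c1CC=C(C)C)[C@H](O)C[C@H](c1ccc(OCOC)cc1)O2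
F6 | step 10 | (2S)-5-hydroxy-7-methoxy-2-[4-(methoxymethoxy)phenyl]-6-(3-methylbut-2-enyl)chroman-4-one | COc1cc2c(c(O)c1CC=C(C)C)C(=O)C[C@@H](c1ccc(OCOC)cc1)O2
F7 | step 4 | 1,3-dimethoxy-5-(methoxymethoxy)-2-(3-methylbut-2-enyl)benzene | COCOc1cc(OC)c(CC=C(C)C)c(OC)c1
F8 | step 4 | [2,4-dimethoxy-6-(methoxymethoxy)-3-(3-methylbut-2-enyl)phenyl]lithium | [Li]c1c(OCOC)cc(OC)c(CC=C(C)C)c1OC
F9 | step 4 | 2-iodo-3,5-dimethoxy-1-(methoxymethoxy)-4-(3-methylbut-2-enyl)benzene | COCOc1cc(OC)c(CC=C(C)C)c(OC)c1I
A1 | alternative 1 | 5,7-dimethoxy-6-(3-methylbut-2-enyl)-2-[4-(triisopropylsilyloxy)phenyl]-4H-1,3-benzodioxin-4-one | COc1cc2c(c(OC)c1CC=C(C)C)C(=O)OC(c1ccc(O[Si](C(C)C)(C(C)C)C(C)C)cc1)O2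
A2 | alternative 1 | 5,7-dimethoxy-4-methylidene-6-(3-methylbut-2-enyl)-2-[4-(triisopropylsilyloxy)phenyl]-4H-1,3-benzodioxine | COc1cc2c(c(OC)c1CC=C(C)C)C(=C)OC(c1ccc(O[Si](C(C)C)(C(C)C)C(C)C)cc1)O2
A3 | alternative 1 | (2S)-5,7-dimethoxy-6-(3-methylbut-2-enyl)-2-[4-(triisopropylsilyloxy)phenyl]chroman-4-one | COc1cc2c(c(OC)c1CC=C(C)C)C(=O)C[C@@H](c1ccc(O[Si](C(C)C)(C(C)C)C(C)C)cc1)O2
A4 | alternative 2 | (2S)-6-(2-diazoacetyl)-2-[4-(triisopropylsilyloxy)phenyl]-2,3-dihydro-4H-pyran-4-one | [N-]=[N+]=CC(=O)C1=CC(=O)C[C@@H](c2ccc(O[Si](C(C)C)(C(C)C)C(C)C)cc2)O1
A5 | alternative 2 | 1-methoxy-5-methylhex-4-en-1-yne | COC#CCC=C(C)C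
A6 | alternative 2 | (2S)-5-hydroxy-7-methoxy-6-(3-methylbut-2-enyl)-2-[4-(triisopropylsilyloxy)phenyl]chroman-4-one | COc1cc2c(c(O)c1CC=C(C)C)C(=O)C[C@@H](c1ccc(O[Si](C(C)C)(C(C)C)C(C)C)cc1)O2
A7 | alternative 3 | tert-butyl{[1-(2,4-dimethoxy-6-{[(1S)-1-[4-(methoxymethoxy)phenyl]prop-2-enyl]oxy}-3-(3-methylbut-2-enyl)phenyl)ethenyl]oxy}dimethylsilane | C=C[C@@H](c1ccc(OCOC)cc1)Oc1cc(OC)c(CC=C(C)C)c(OC)c1C(=C)O[Si](C)(C)C(C)(C)C
A8 | alternative 3 | tert-butyl{[(2S)-5,7-dimethoxy-2-[4-(methoxymethoxy)phenyl]-6-(3-methylbut-2-enyl)-2H-chromen-4-yl]oxy}dimethylsilane | COc1cc2c(c(OC)c1CC=C(C)C)C(O[Si](C)(C)C(C)(C)C)=C[C@@H](c1ccc(OCOC)cc1)O2
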